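**Retrosynthetic overview**
1. The phenol/acid pair of the target is an opened dihydrocoumarin. The C6–CH(propyl) bond and its (R) centre come from an iminium-catalysed Friedel–Crafts alkylation/hemiacetalisation of a C8-prenylated chroman-5-ol with (E)-hex-2-enal, followed by lactol oxidation and lactone hydrolysis.
2. The C8 prenyl group comes from directed lithiation of the O-TIPS chromanol. Ring B is closed before that by Mitsunobu O1–C2 etherification with inversion at C2.
3. The strategy rests on the O1–C2H(CH3)–C3H(CH3)–C4H2 chain of ring B (trans methyls), which hangs from C4a between the oxygen-bearing carbons C5 and C8a. It is read as a benzylic CH2–B bond into which two CH(CH3) units are inserted in turn (C4–C3, then C3–C2), with C2 made in the configuration opposite to the target.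
4. The benzylic boronic ester comes from bis-MOM 5-methoxyresorcinol by lithiation between the two acetals and an aryl shift from boron to carbon on a bromomethyl boronate.
5. Ring order: ring A (arene) is bought, ring B (dihydropyran) closes in step 7, and a temporary lactol/lactone ring on O5/C6 forms in step 11 and is opened in step 13.

Key step: step 4

Assumption: lactol 23 is formed and carried on as a mixture of anomers at its hemiacetal carbon (left undefined in its SMILES); both converge in step 12.

**Route**

Step 1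
Reactants: 1 5-methoxyresorcinol
Product: 2 1-methoxy-3,5-bis(methoxymethoxy)benzene
Conditions: NaH (2.5 equiv), MOMCl (2.5 equiv), DMF, 0 °C to rt
Reagents that add atoms: chloromethyl methyl ether, COCCl
Why: Williamson-type O-alkylation of both phenoxides with the reactive chloromethyl ether gives the bis-MOM ether, whose acetal oxygens later direct lithiation.

Step 2
Reactants: 2 1-methoxy-3,5-bis(methoxymethoxy)benzene; 3 2-(bromomethyl)-4,4,5,5-tetramethyl-1,3,2-dioxaborolane
Product: 6 2-[4-methoxy-2,6-bis(methoxymethoxy)benzyl]-4,4,5,5-tetramethyl-1,3,2-dioxaborolane, via aryllithium 4 (not isolated), via bromomethyl ate complex 5 (not isolated)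
Conditions: n-BuLi (1.1 equiv), THF, 0 °C, 1 h; then 3 (1.2 equiv), −78 °C to rt, 16 h
Reagents that add atoms: none
Why: Directed ortho-metalation takes place at the CH flanked by the two chelating OMOM groups, the aryllithium adds to boron, and on warming the aryl group undergoes a Matteson-type 1,2-shift from boron to carbon with loss of bromide (the bromide is chosen over the iodide so that halogen–lithium exchange does not compete).

Step 3
Reactants: 7 2,4,6-triisopropylbenzoic acid
Product: 8 ethyl 2,4,6-triisopropylbenzoate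
Conditions: EtI, K2CO3, DMF, 40 °C
Reagents that add atoms: ethyl iodide, CCI
Why: SN2 O-alkylation of the hindered carboxylate with ethyl iodide avoids any reaction at the shielded carbonyl and gives the ester whose OCH2CH3 group supplies the two CH(CH3) units.

Step 4
Reactants: 6 2-[4-methoxy-2,6-bis(methoxymethoxy)benzyl]-4,4,5,5-tetramethyl-1,3,2-dioxaborolane; 8 ethyl 2,4,6-triisopropylbenzoate (two charges)
Product: 13 2-[(2R,3R)-4-[4-methoxy-2,6-bis(methoxymethoxy)phenyl]-3-methylbutan-2-yl]-4,4,5,5-tetramethyl-1,3,2-dioxaborolane, via lithiated benzoate 9 (not isolated), via first ate complex 10 (not isolated), via monohomologated boronic ester 11 (not isolated), via second ate complex 12 (not isolated)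
Conditions: 8 (1.15 equiv), (−)-sparteine (1.15 equiv), s-BuLi (1.1 equiv), Et2O, −78 °C, 5 h; 6, −78 °C, 2 h; −40 °C, 1 h; reflux, 3 h; cooled solution cannulated into a second charge of 9 [8 (1.5 equiv), (−)-sparteine, s-BuLi, Et2O, −78 °C]; −78 °C, 3 h; −40 °C, 1 h; reflux, 16 h
Reagents that add atoms: none
Why: s-BuLi/(−)-sparteine removes the pro-S α-proton of 8 to give the configurationally stable carbenoid 9, which adds to boron of 6 with retention at carbon to give ate complex 10; on warming the benzyl group shifts from boron to carbon anti-periplanar to the departing triisopropylbenzoate (inversion at the carbenoid carbon), forming C4–C3 and the (R) centre of 11. A second charge of 9 repeats the sequence on the secondary boronic ester through 12, the stereogenic alkyl group migrating with retention, which forms C3–C2 and the second (R) centre of 13. The closest known reaction type is iterative lithiation–borylation (assembly-line homologation of boronic esters with lithiated triisopropylbenzoates). No ring closes in this step. Both stereocentres are under reagent control by the (−)-sparteine used in each round, and the existing centre of 11 is expected to have little influence on the second insertion. The step needs complete ate-complex formation without double insertion, which the small excess of 9, the unhindered CH2–B of 6 and the hold at −40 °C (meant to let surplus 9 decay before 10 or 12 rearranges) should secure.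

Step 5
Reactants: 13 2-[(2R,3R)-4-[4-methoxy-2,6-bis(methoxymethoxy)phenyl]-3-methylbutan-2-yl]-4,4,5,5-tetramethyl-1,3,2-dioxaborolane
Product: 14 (2R,3R)-4-[4-methoxy-2,6-bis(methoxymethoxy)phenyl]-3-methylbutan-2-ol
Conditions: H2O2 (30% aq.), NaOH (2 M aq.), THF, 0 °C to rt
Reagents that add atoms: hydrogen peroxide, OO
Why: Boronate oxidation proceeds by a 1,2-shift of carbon from boron to oxygen with retention, so the (2R,3R) boronate should give the (2R,3R) alcohol, and MOM ethers are stable to basic peroxide.

Step 6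
Reactants: 14 (2R,3R)-4-[4-methoxy-2,6-bis(methoxymethoxy)phenyl]-3-methylbutan-2-ol
Product: 15 2-[(2R,3R)-3-hydroxy-2-methylbutyl]-5-methoxybenzene-1,3-diol
Conditions: HCl (cat.), MeOH, 40 °C
Reagents that add atoms: none
Why: Acid-catalysed acetal exchange with methanol removes both MOM groups while the non-benzylic secondary alcohol and both stereocentres are left untouched.

Step 7
Reactants: 15 2-[(2R,3R)-3-hydroxy-2-methylbutyl]-5-methoxybenzene-1,3-diol
Product: 16 (2S,3R)-7-methoxy-2,3-dimethyl-3,4-dihydro-2H-chromen-5-ol (trans-2,3-dimethyl)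
Conditions: PPh3, DIAD, THF (0.02 M), 0 °C to rt
Reagents that add atoms: none
Why: Intramolecular Mitsunobu etherification, in which the alkoxyphosphonium ion of the secondary alcohol is displaced by a phenoxide in a 6-exo-tet closure with inversion, turns the (2R) carbinol into the (2S) C2 of ring B; the two phenols are equivalent by rotation about the aryl–CH2 bond, so one product results and the other OH stays as C5–OH.

Step 8
Reactants: 16 (2S,3R)-7-methoxy-2,3-dimethyl-3,4-dihydro-2H-chromen-5-ol
Product: 17 triisopropyl{[(2S,3R)-7-methoxy-2,3-dimethyl-3,4-dihydro-2H-chromen-5-yl]oxy}silane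
Conditions: TIPSCl, imidazole, DMF, rt
Reagents that add atoms: chlorotriisopropylsilane, CC(C)[Si](Cl)(C(C)C)C(C)C
Why: Silylation of the phenol installs a bulky, weakly coordinating group that protects the OH and shields the neighbouring C6–H from lithiation.

Step 9
Reactants: 17 triisopropyl{[(2S,3R)-7-methoxy-2,3-dimethyl-3,4-dihydro-2H-chromen-5-yl]oxy}silane; 18 prenyl bromide (1-bromo-3-methylbut-2-ene)
Product: 20 triisopropyl{[(2S,3R)-7-methoxy-2,3-dimethyl-8-(3-methylbut-2-en-1-yl)-3,4-dihydro-2H-chromen-5-yl]oxy}silane, via C8 aryllithium 19 (not isolated)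
Conditions: n-BuLi, TMEDA, Et2O, 0 °C to rt; then CuI (10 mol %), 18, THF, −78 °C to rt
Reagents that add atoms: none
Why: Directed ortho-metalation should occur at C8, the only ring CH flanked by two unhindered ether oxygens (C7–OMe and O1), and the aryllithium is then allylated at the primary carbon of prenyl bromide under copper catalysis (SN2, no allylic transposition).

Step 10
Reactants: 20 triisopropyl{[(2S,3R)-7-methoxy-2,3-dimethyl-8-(3-methylbut-2-en-1-yl)-3,4-dihydro-2H-chromen-5-yl]oxy}silane
Product: 21 (2S,3R)-7-methoxy-2,3-dimethyl-8-(3-methylbut-2-en-1-yl)-3,4-dihydro-2H-chromen-5-ol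
Conditions: Bu4NF, THF, 0 °C
Reagents that add atoms: none
Why: Fluoride cleaves the aryl silyl ether selectively and frees the C5 phenol next to C6, now the only unsubstituted ring position.

Step 11
Reactants: 21 (2S,3R)-7-methoxy-2,3-dimethyl-8-(3-methylbut-2-en-1-yl)-3,4-dihydro-2H-chromen-5-ol; 22 (E)-hex-2-enal
Product: 23 (4R,8S,9R)-5-methoxy-8,9-dimethyl-6-(3-methylbut-2-en-1-yl)-4-propyl-3,4,9,10-tetrahydro-2H,8H-pyrano[2,3-f]chromen-2-ol (mixture of C2 anomers)
Conditions: (S)-2-[diphenyl(trimethylsilyloxy)methyl]pyrrolidine (20 mol %), PhCO2H (20 mol %), toluene, 0 °C to rt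
Reagents that add atoms: none
Why: Iminium-catalysed Friedel–Crafts alkylation of an electron-rich phenol with an enal followed by hemiacetalisation: C6 (ortho to the OH and the only free ring position) attacks the β-carbon of the (E)-iminium ion of 22 on the face away from the diphenyl(silyloxy)methyl group of the (S)-catalyst, which should set the (R) benzylic centre, and the released aldehyde is trapped by the C5 hydroxyl as the lactol.

Step 12
Reactants: 23 (4R,8S,9R)-5-methoxy-8,9-dimethyl-6-(3-methylbut-2-en-1-yl)-4-propyl-3,4,9,10-tetrahydro-2H,8H-pyrano[2,3-f]chromen-2-ol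
Product: 24 (4R,8S,9R)-5-methoxy-8,9-dimethyl-6-(3-methylbut-2-en-1-yl)-4-propyl-3,4,9,10-tetrahydro-2H,8H-pyrano[2,3-f]chromen-2-one
Conditions: Pr4N[RuO4] (5 mol %), N-methylmorpholine N-oxide, 4 Å MS, CH2Cl2, rt
Reagents that add atoms: none
Why: Ley–Griffith oxidation converts both lactol anomers into the dihydrocoumarin lactone under neutral conditions that leave the prenyl alkene and the electron-rich arene alone.

Step 13
Reactants: 24 (4R,8S,9R)-5-methoxy-8,9-dimethyl-6-(3-methylbut-2-en-1-yl)-4-propyl-3,4,9,10-tetrahydro-2H,8H-pyrano[2,3-f]chromen-2-one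
Product: 25 (3R)-3-[(2S,3R)-5-hydroxy-7-methoxy-2,3-dimethyl-8-(3-methylbut-2-en-1-yl)-3,4-dihydro-2H-chromen-6-yl]hexanoic acid (CNP0275989.1)
Conditions: LiOH, THF/H2O, 0 °C to rt; then 1 M HCl to pH 4, 0 °C, extraction without heating
Reagents that add atoms: lithium hydroxide, [Li+].[OH-]
Why: Saponification opens the aryl ester lactone to phenol and carboxylate without touching the β-stereocentre, and cold acidification to pH 4 should deliver the hydroxy acid before it can relactonise.

**Compound list**
1 | 5-methoxyresorcinol | COc1cc(O)cc(O)c1 | starting material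
2 | 1-methoxy-3,5-bis(methoxymethoxy)benzene | COCOc1cc(OC)cc(OCOC)c1 | intermediate
3 | 2-(bromomethyl)-4,4,5,5-tetramethyl-1,3,2-dioxaborolane | BrCB1OC(C)(C)C(C)(C)O1 | starting material
4 | [4-methoxy-2,6-bis(methoxymethoxy)phenyl]lithium | [Li]c1c(OCOC)cc(OC)cc1OCOC | intermediate
5 | lithium (bromomethyl)[4-methoxy-2,6-bis(methoxymethoxy)phenyl](pinacolato)borate | [Li+].BrC[B-]1(c2c(OCOC)cc(OC)cc2OCOC)OC(C)(C)C(C)(C)O1 | intermediate
6 | 2-[4-methoxy-2,6-bis(methoxymethoxy)benzyl]-4,4,5,5-tetramethyl-1,3,2-dioxaborolane | COCOc1cc(OC)cc(OCOC)c1CB1OC(C)(C)C(C)(C)O1 | intermediate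
7 | 2,4,6-triisopropylbenzoic acid | CC(C)c1cc(C(C)C)c(C(=O)O)c(C(C)C)c1 | starting material
8 | ethyl 2,4,6-triisopropylbenzoate | CCOC(=O)c1c(C(C)C)cc(C(C)C)cc1C(C)C | intermediate
9 | (S)-1-lithioethyl 2,4,6-triisopropylbenzoate, (−)-sparteine complex | C[C@H]([Li])OC(=O)c1c(C(C)C)cc(C(C)C)cc1C(C)C | intermediate
10 | lithium ate complex of 6 with 9, (S) at the O-bearing carbon | [Li+].C[C@@H](OC(=O)c1c(C(C)C)cc(C(C)C)cc1C(C)C)[B-]1(Cc2c(OCOC)cc(OC)cc2OCOC)OC(C)(C)C(C)(C)O1 | intermediate
11 | 2-[(2R)-1-[4-methoxy-2,6-bis(methoxymethoxy)phenyl]propan-2-yl]-4,4,5,5-tetramethyl-1,3,2-dioxaborolane | CC1(C)OB(OC1(C)C)[C@H](C)Cc1c(OCOC)cc(OC)cc1OCOC | intermediate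
12 | lithium ate complex of 11 with 9, (S) at the O-bearing carbon, (R) at the B-bound alkyl carbon | [Li+].C[C@@H](OC(=O)c1c(C(C)C)cc(C(C)C)cc1C(C)C)[B-]1([C@H](C)Cc2c(OCOC)cc(OC)cc2OCOC)OC(C)(C)C(C)(C)O1 | intermediate
13 | 2-[(2R,3R)-4-[4-methoxy-2,6-bis(methoxymethoxy)phenyl]-3-methylbutan-2-yl]-4,4,5,5-tetramethyl-1,3,2-dioxaborolane | CC1(C)OB(OC1(C)C)[C@H](C)[C@H](C)Cc1c(OCOC)cc(OC)cc1OCOC | intermediate
14 | (2R,3R)-4-[4-methoxy-2,6-bis(methoxymethoxy)phenyl]-3-methylbutan-2-ol | O[C@H](C)[C@H](C)Cc1c(OCOC)cc(OC)cc1OCOC | intermediate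
15 | 2-[(2R,3R)-3-hydroxy-2-methylbutyl]-5-methoxybenzene-1,3-diol | O[C@H](C)[C@H](C)Cc1c(O)cc(OC)cc1O | intermediate
16 | (2S,3R)-7-methoxy-2,3-dimethyl-3,4-dihydro-2H-chromen-5-ol | COc1cc(O)c2c(c1)O[C@@H](C)[C@H](C)C2 | intermediate
17 | triisopropyl{[(2S,3R)-7-methoxy-2,3-dimethyl-3,4-dihydro-2H-chromen-5-yl]oxy}silane | COc1cc(O[Si](C(C)C)(C(C)C)C(C)C)c2c(c1)O[C@@H](C)[C@H](C)C2 | intermediate
18 | prenyl bromide (1-bromo-3-methylbut-2-ene) | CC(C)=CCBr | starting material
19 | 8-lithio derivative of 17 | COc1cc(O[Si](C(C)C)(C(C)C)C(C)C)c2c(c1[Li])O[C@@H](C)[C@H](C)C2 | intermediate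
20 | triisopropyl{[(2S,3R)-7-methoxy-2,3-dimethyl-8-(3-methylbut-2-en-1-yl)-3,4-dihydro-2H-chromen-5-yl]oxy}silane | COc1cc(O[Si](C(C)C)(C(C)C)C(C)C)c2c(c1CC=C(C)C)O[C@@H](C)[C@H](C)C2 | intermediate
21 | (2S,3R)-7-methoxy-2,3-dimethyl-8-(3-methylbut-2-en-1-yl)-3,4-dihydro-2H-chromen-5-ol | COc1cc(O)c2c(c1CC=C(C)C)O[C@@H](C)[C@H](C)C2 | intermediate
22 | (E)-hex-2-enal | CCC/C=C/C=O | starting material
23 | (4R,8S,9R)-5-methoxy-8,9-dimethyl-6-(3-methylbut-2-en-1-yl)-4-propyl-3,4,9,10-tetrahydro-2H,8H-pyrano[2,3-f]chromen-2-ol, mixture of C2 anomers | CCC[C@H](CC3O)c1c(O3)c2c(c(CC=C(C)C)c1OC)O[C@@H](C)[C@H](C)C2 | intermediate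
24 | (4R,8S,9R)-5-methoxy-8,9-dimethyl-6-(3-methylbut-2-en-1-yl)-4-propyl-3,4,9,10-tetrahydro-2H,8H-pyrano[2,3-f]chromen-2-one | CCC[C@H](CC3=O)c1c(O3)c2c(c(CC=C(C)C)c1OC)O[C@@H](C)[C@H](C)C2 | intermediate
25 | (3R)-3-[(2S,3R)-5-hydroxy-7-methoxy-2,3-dimethyl-8-(3-methylbut-2-en-1-yl)-3,4-dihydro-2H-chromen-6-yl]hexanoic acid | CCC[C@H](CC(=O)O)c1c(O)c2c(c(CC=C(C)C)c1OC)O[C@@H](C)[C@H](C)C2 | target

**Step count**
Total: 13 steps. Longest linear sequence: 12 steps (steps 1, 2, 4–13 from compound 1); step 3 is a one-step branch that supplies 8.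

**Steps most likely to fail**

Step 4. The second insertion may stall because the sparteine-bound carbenoid forms the ate complex only slowly at the secondary boron centre of 11, and surplus carbenoid carried through the one-pot sequence may insert a third time; either process would erode purity and stereochemical integrity. The fallback sets out from 6 and runs the two insertions as separate, isolated operations with a diamine-free carbenoid whose configuration is fixed beforehand. Ester 8 is lithiated with s-BuLi/(−)-sparteine and trapped with Me3SnCl to give (S)-1-(trimethylstannyl)ethyl 2,4,6-triisopropylbenzoate F1, which is recrystallised to high enantiopurity. Tin–lithium exchange of this stannane (n-BuLi, Et2O, −78 °C) gives the sparteine-free (S)-carbenoid, which converts 6 into 11 (isolated in this variant); a second cycle with the same stannane converts 11 into 13, where the route is rejoined.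

Step 11. C-alkylation at the crowded C6 may be slow, reversible O-addition of the phenol to the iminium ion may compete, and facial discrimination with an aliphatic enal may be incomplete. The fallback sets out from 21. Magnesium-mediated ortho-formylation (MgCl2, Et3N, paraformaldehyde, MeCN, reflux) gives (2S,3R)-5-hydroxy-7-methoxy-2,3-dimethyl-8-(3-methylbut-2-en-1-yl)-3,4-dihydro-2H-chromene-6-carbaldehyde F2. Wittig olefination with Ph3P=CHCO2Et in hot N,N-diethylaniline and lactonisation in the same pot give the coumarin (8S,9R)-5-methoxy-8,9-dimethyl-6-(3-methylbut-2-en-1-yl)-9,10-dihydro-2H,8H-pyrano[2,3-f]chromen-2-one F3. Copper-catalysed enantioselective conjugate addition of n-PrMgBr (CuBr·SMe2, Josiphos-type ferrocenyl diphosphine, ligand enantiomer chosen to deliver propyl to the face that gives 4R) then leads to lactone 24, where the route is rejoined.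

Step 9. Deprotonation may stray to C6 despite the silyl shield, giving the wrong regioisomer or silyl migration. The fallback sets out from 17 and replaces directed deprotonation by electrophilic substitution. NBS in MeCN at 0 °C should brominate para to the silyloxy group, away from its bulk, to give {[(2S,3R)-8-bromo-7-methoxy-2,3-dimethyl-3,4-dihydro-2H-chromen-5-yl]oxy}triisopropylsilane F4. Bromine–lithium exchange (t-BuLi, THF, −78 °C) regenerates aryllithium 19 at a defined position, and the same CuI-catalysed allylation with 18 gives 20, where the route is rejoined.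

**Further compounds**
F1 | step 4 | (S)-1-(trimethylstannyl)ethyl 2,4,6-triisopropylbenzoate | C[C@@H](OC(=O)c1c(C(C)C)cc(C(C)C)cc1C(C)C)[Sn](C)(C)C
F2 | step 11 | (2S,3R)-5-hydroxy-7-methoxy-2,3-dimethyl-8-(3-methylbut-2-en-1-yl)-3,4-dihydro-2H-chromene-6-carbaldehyde | COc1c(C=O)c(O)c2c(c1CC=C(C)C)O[C@@H](C)[C@H](C)C2
F3 | step 11 | (8S,9R)-5-methoxy-8,9-dimethyl-6-(3-methylbut-2-en-1-yl)-9,10-dihydro-2H,8H-pyrano[2,3-f]chromen-2-one | O=C3C=Cc1c(O3)c2c(c(CC=C(C)C)c1OC)O[C@@H](C)[C@H](C)C2
F4 | step 9 | {[(2S,3R)-8-bromo-7-methoxy-2,3-dimethyl-3,4-dihydro-2H-chromen-5-yl]oxy}triisopropylsilane | COc1cc(O[Si](C(C)C)(C(C)C)C(C)C)c2c(c1Br)O[C@@H](C)[C@H](C)C2
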